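The isoflavone is cut at its C4 carbonyl, which joins C4a of ring A to the aryl-bearing C3 of ring C, and at the O1–C2 ether bond. A single palladium-catalysed operation should therefore unite 2-iodo-3,5-dimethoxyphenol, carbon monoxide and a 1-(2,4,5-trimethoxyphenyl)vinyl pinacol boronate. Carbonylative Suzuki coupling makes C4a–C4 and C4–C3, and the neighbouring phenoxide then closes O1–C2 by conjugate addition to give the 5,7-dimethoxyisoflavanone. Since the iodine already defines C4a, ring A poses no regiochemical question. Dehydrogenation, 5-O-demethylation, para-hydroxylation, oxidation to the 5,8-quinone and prenyl transfer to C6, the only free quinone carbon, then lead to the target.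

Key step: step 4

Remark on the chemistry: the target has no stereocentre, so isoflavanone 9 is made and used as the racemate; its C3 centre is erased in step 5.

Step 1
Reactants: 1 3,5-dimethoxyphenol
Product: 2 2-iodo-3,5-dimethoxyphenol
Conditions: NIS (1.0 equiv), CH2Cl2, −20 to 0 °C
Reagents that add atoms: N-iodosuccinimide, O=C1CCC(=O)N1I
Why: Electrophilic aromatic iodination of a phenol: both positions ortho to the hydroxyl are equivalent and less hindered than C4 between the two methoxy groups, so mono-iodination there should prevail, and any 4-iodo isomer can be removed by chromatography.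

Step 2
Reactants: 3 2,4,5-trimethoxyacetophenone
Product: 5 1-(2,4,5-trimethoxyphenyl)ethenyl trifluoromethanesulfonate, via potassium enolate 4 (not isolated)
Conditions: KN(SiMe3)2, THF, −78 °C; then PhNTf2, −78 to 0 °C
Reagents that add atoms: N-phenylbis(trifluoromethanesulfonimide), O=S(=O)(N(c1ccccc1)S(=O)(=O)C(F)(F)F)C(F)(F)F
Why: Enol triflate formation: kinetic enolisation of a methyl aryl ketone with only one enolisable position, then O-triflation of the enolate, should give the vinyl triflate, which is best used promptly because the electron-rich aryl group makes it acid-sensitive.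

Step 3
Reactants: 5 1-(2,4,5-trimethoxyphenyl)ethenyl trifluoromethanesulfonate
Product: 6 4,4,5,5-tetramethyl-2-[1-(2,4,5-trimethoxyphenyl)ethenyl]-1,3,2-dioxaborolane
Conditions: B2pin2, PdCl2(PPh3)2 (3 mol %), PPh3, KOPh, toluene, 50 °C
Reagents that add atoms: bis(pinacolato)diboron, CC1(C)OB(OC1(C)C)B1OC(C)(C)C(C)(C)O1
Why: Miyaura borylation of an alkenyl triflate: zerovalent palladium inserts into the C–O bond, the phenoxide ligand mediates boryl transfer from the diboron and reductive elimination forms the C–B bond, the weak base keeping the product from coupling with remaining triflate.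

Step 4
Reactants: 2 2-iodo-3,5-dimethoxyphenol; 6 4,4,5,5-tetramethyl-2-[1-(2,4,5-trimethoxyphenyl)ethenyl]-1,3,2-dioxaborolane; 7 carbon monoxide
Product: 9 (±)-5,7-dimethoxy-3-(2,4,5-trimethoxyphenyl)chroman-4-one, via hydroxyaryl vinyl ketone 8 (not isolated)
Conditions: Pd(OAc)2 (5 mol %), di(1-adamantyl)-n-butylphosphine (10 mol %), K2CO3 (3 equiv), CO (5 bar), 1,4-dioxane/H2O (20:1), 80 °C
Reagents that add atoms: none
Why: Zerovalent palladium, formed in the flask from Pd(OAc)2 and the phosphine, inserts into the C–I bond of 2, CO migratory insertion gives the aroylpalladium complex, boronate 6 transmetalates under carbonate activation and reductive elimination releases enone 8, so that C4a–C4 and C4–C3 arise in one catalytic cycle. The closest known reactions are the carbonylative Suzuki–Miyaura coupling of aryl iodides with alkenylboron reagents and the base-mediated cyclisation of 2'-hydroxy alpha-methylene deoxybenzoins to isoflavanones. The phenoxide of 8 then adds to the terminal CH2 of the enone in a 6-endo-trig oxa-Michael closure that forms O1–C2 and ring C. The new C3 centre comes from unselective protonation of the resulting enolate, so 9 is racemic, which does not matter because step 5 removes this centre. The step needs carbonylative coupling to win over direct coupling and over capture of the aroyl complex by phenoxide as an ester: CO pressure and the electron-rich aryl–palladium intermediate flanked by two ortho substituents should make CO insertion faster than transmetalation, and an excess of 6 should keep ketone formation ahead of O-acylation.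

Step 5
Reactants: 9 (±)-5,7-dimethoxy-3-(2,4,5-trimethoxyphenyl)chroman-4-one
Product: 10 5,7-dimethoxy-3-(2,4,5-trimethoxyphenyl)-4H-chromen-4-one
Conditions: DDQ (1.5 equiv), 1,4-dioxane, reflux
Reagents that add atoms: none
Why: Quinone dehydrogenation of a chroman-4-one to the chromone: DDQ abstracts hydride from C2, where O1 stabilises the oxocarbenium ion, and loss of the C3 proton gives the isoflavone and erases the C3 stereocentre.

Step 6
Reactants: 10 5,7-dimethoxy-3-(2,4,5-trimethoxyphenyl)-4H-chromen-4-one
Product: 11 5-hydroxy-7-methoxy-3-(2,4,5-trimethoxyphenyl)-4H-chromen-4-one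
Conditions: BCl3 (1.5 equiv), CH2Cl2, −78 to 0 °C; then H2O
Reagents that add atoms: none
Why: Chelation-directed Lewis acid ether cleavage: boron bridges the C4 carbonyl oxygen and the peri 5-methoxy oxygen in a six-membered chelate, so chloride removes only that methyl group while the four non-chelating methoxy groups should persist at low temperature.

Step 7
Reactants: 11 5-hydroxy-7-methoxy-3-(2,4,5-trimethoxyphenyl)-4H-chromen-4-one
Product: 13 5,8-dihydroxy-7-methoxy-3-(2,4,5-trimethoxyphenyl)-4H-chromen-4-one, via potassium 8-sulfate 12 (not isolated)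
Conditions: K2S2O8, aq KOH, pyridine, 15 °C; then aq HCl, Na2SO3, 80 °C
Reagents that add atoms: potassium peroxodisulfate, [K+].[K+].[O-]S(=O)(=O)OOS(=O)(=O)[O-]
Why: Elbs persulfate oxidation: the C5 phenoxide attacks a peroxide oxygen through its para carbon C8 to give the aryl sulfate, which hot acid hydrolyses to the phenol, and ring B, which has no free hydroxyl, should not react.

Step 8
Reactants: 13 5,8-dihydroxy-7-methoxy-3-(2,4,5-trimethoxyphenyl)-4H-chromen-4-one
Product: 14 7-methoxy-3-(2,4,5-trimethoxyphenyl)-4H-chromene-4,5,8-trione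
Conditions: Ag2O, MgSO4, CH2Cl2, rt, dark
Reagents that add atoms: none
Why: Oxidation of a para-hydroquinone to the para-quinone by Ag2O, a mild two-electron oxidant that should leave the trimethoxyphenyl ring and the pyranone untouched.

Step 9
Reactants: 14 7-methoxy-3-(2,4,5-trimethoxyphenyl)-4H-chromene-4,5,8-trione; 15 tributyl(3-methylbut-2-enyl)stannane
Product: 16 5,8-dihydroxy-7-methoxy-6-(3-methylbut-2-enyl)-3-(2,4,5-trimethoxyphenyl)-4H-chromen-4-one
Conditions: BF3·OEt2 (2.5 equiv), CH2Cl2, −78 to −40 °C; aq KF
Reagents that add atoms: none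
Why: Lewis-acid-promoted allylation of a quinone by an allylstannane: the BF3-activated quinone should take up the prenyl group at C6, its only hydrogen-bearing ring carbon, in the linear form that this reaction class is known to deliver, enolisation then gives the 5,8-hydroquinone directly, and the low temperature should keep the prenyl group from cyclising onto the 5-hydroxyl.

Compound list
1 | 3,5-dimethoxyphenol | COc1cc(O)cc(OC)c1 | starting material
2 | 2-iodo-3,5-dimethoxyphenol | COc1cc(O)c(I)c(OC)c1 | intermediate
3 | 2,4,5-trimethoxyacetophenone | CC(=O)c1cc(OC)c(OC)cc1OC | starting material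
4 | potassium 1-(2,4,5-trimethoxyphenyl)ethenolate | [K+].[O-]C(=C)c1cc(OC)c(OC)cc1OC | intermediate
5 | 1-(2,4,5-trimethoxyphenyl)ethenyl trifluoromethanesulfonate | C=C(OS(=O)(=O)C(F)(F)F)c1cc(OC)c(OC)cc1OC | intermediate
6 | 4,4,5,5-tetramethyl-2-[1-(2,4,5-trimethoxyphenyl)ethenyl]-1,3,2-dioxaborolane | C=C(B1OC(C)(C)C(C)(C)O1)c1cc(OC)c(OC)cc1OC | intermediate
7 | carbon monoxide | [C-]#[O+] | starting material
8 | 1-(2-hydroxy-4,6-dimethoxyphenyl)-2-(2,4,5-trimethoxyphenyl)prop-2-en-1-one | C=C(C(=O)c1c(O)cc(OC)cc1OC)c1cc(OC)c(OC)cc1OC | intermediate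
9 | (±)-5,7-dimethoxy-3-(2,4,5-trimethoxyphenyl)chroman-4-one (racemic at C3) | COc1cc(OC)c2c(c1)OCC(c1cc(OC)c(OC)cc1OC)C2=O | intermediate
10 | 5,7-dimethoxy-3-(2,4,5-trimethoxyphenyl)-4H-chromen-4-one | COc1cc(OC)c2c(=O)c(-c3cc(OC)c(OC)cc3OC)coc2c1 | intermediate
11 | 5-hydroxy-7-methoxy-3-(2,4,5-trimethoxyphenyl)-4H-chromen-4-one | COc1cc(O)c2c(=O)c(-c3cc(OC)c(OC)cc3OC)coc2c1 | intermediate
12 | potassium 5-hydroxy-7-methoxy-4-oxo-3-(2,4,5-trimethoxyphenyl)-4H-chromen-8-yl sulfate | COc1cc(O)c2c(=O)c(-c3cc(OC)c(OC)cc3OC)coc2c1OS(=O)(=O)[O-].[K+] | intermediate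
13 | 5,8-dihydroxy-7-methoxy-3-(2,4,5-trimethoxyphenyl)-4H-chromen-4-one | COc1cc(O)c2c(=O)c(-c3cc(OC)c(OC)cc3OC)coc2c1O | intermediate
14 | 7-methoxy-3-(2,4,5-trimethoxyphenyl)-4H-chromene-4,5,8-trione | COC1=CC(=O)C2=C(OC=C(c3cc(OC)c(OC)cc3OC)C2=O)C1=O | intermediate
15 | tributyl(3-methylbut-2-enyl)stannane | CCCC[Sn](CCCC)(CCCC)CC=C(C)C | starting material
16 | 5,8-dihydroxy-7-methoxy-6-(3-methylbut-2-enyl)-3-(2,4,5-trimethoxyphenyl)-4H-chromen-4-one | COc1cc(OC)c(-c2coc3c(O)c(OC)c(CC=C(C)C)c(O)c3c2=O)cc1OC | target

Total step count: 9. Longest linear sequence: 8 steps (steps 2 to 9, from 3).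

Steps most likely to fail

Step 4. The aryl–palladium intermediate may couple with the boronate before CO inserts, the aroyl complex may be intercepted by phenoxide to give esters and oligomers, or the hindered 1,1-disubstituted vinyl boronate may transmetalate too slowly and be lost by protodeboronation. The fallback builds ring C by the deoxybenzoin route and sets out from 1. Friedel–Crafts acylation of 1 with (2,4,5-trimethoxyphenyl)acetic acid in BF3·OEt2 at 80 °C should give, through the chelated ortho-hydroxy ketone, 1-(2-hydroxy-4,6-dimethoxyphenyl)-2-(2,4,5-trimethoxyphenyl)ethan-1-one F1. Heating F1 with N,N-dimethylformamide dimethyl acetal in toluene should form the enaminone 3-(dimethylamino)-1-(2-hydroxy-4,6-dimethoxyphenyl)-2-(2,4,5-trimethoxyphenyl)prop-2-en-1-one F2, which closes onto the phenol with loss of dimethylamine. The route is rejoined at isoflavone 10, so steps 1 to 5 are not needed.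

Step 9. Allyl transfer may go to the wrong site (addition at the C8 carbonyl or displacement of the 7-methoxy group instead of bonding at C6), the prenyl group may arrive transposed, or the Lewis acid may cyclise it onto the 5-hydroxyl. The fallback replaces direct allylation by halogenation and cross-coupling and sets out from 14. Bromine in CH2Cl2 at 0 °C followed by Et3N should add to and re-eliminate from the enol-ether carbon C6 to give 6-bromo-7-methoxy-3-(2,4,5-trimethoxyphenyl)-4H-chromene-4,5,8-trione F3. Stille coupling of F3 with stannane 15 under Pd(PPh3)4 in 1,4-dioxane at 80 °C should give 7-methoxy-6-(3-methylbut-2-enyl)-3-(2,4,5-trimethoxyphenyl)-4H-chromene-4,5,8-trione F4. Reduction of F4 with aqueous Na2S2O4 returns to the route at target 16.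

Step 7. The chelated, carbonyl-deactivated phenoxide may react too slowly with persulfate, and prolonged exposure to aqueous alkali may open the pyranone ring at C2. The fallback uses a stronger electrophile and an azo–amine–quinone sequence, and sets out from 11. Coupling with 4-sulfobenzenediazonium chloride (from sulfanilic acid, NaNO2 and HCl) in cold aqueous Na2CO3/pyridine should occur para to the phenoxide to give sodium 4-{(E)-[5-hydroxy-7-methoxy-4-oxo-3-(2,4,5-trimethoxyphenyl)-4H-chromen-8-yl]diazenyl}benzenesulfonate F5. Reduction of F5 with Na2S2O4 should give 8-amino-5-hydroxy-7-methoxy-3-(2,4,5-trimethoxyphenyl)-4H-chromen-4-one F6. Oxidation of this para-aminophenol with FeCl3 in aqueous HCl should give quinone 14, where the route is rejoined, so 13 and step 8 are bypassed.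

Further compounds
F1 | step 4 | 1-(2-hydroxy-4,6-dimethoxyphenyl)-2-(2,4,5-trimethoxyphenyl)ethan-1-one | COc1cc(O)c(C(=O)Cc2cc(OC)c(OC)cc2OC)c(OC)c1
F2 | step 4 | 3-(dimethylamino)-1-(2-hydroxy-4,6-dimethoxyphenyl)-2-(2,4,5-trimethoxyphenyl)prop-2-en-1-one (alkene geometry not defined, lost on ring closure) | CN(C)C=C(C(=O)c1c(O)cc(OC)cc1OC)c1cc(OC)c(OC)cc1OC
F3 | step 9 | 6-bromo-7-methoxy-3-(2,4,5-trimethoxyphenyl)-4H-chromene-4,5,8-trione | COC1=C(Br)C(=O)C2=C(OC=C(c3cc(OC)c(OC)cc3OC)C2=O)C1=O
F4 | step 9 | 7-methoxy-6-(3-methylbut-2-enyl)-3-(2,4,5-trimethoxyphenyl)-4H-chromene-4,5,8-trione | COC1=C(CC=C(C)C)C(=O)C2=C(OC=C(c3cc(OC)c(OC)cc3OC)C2=O)C1=O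
F5 | step 7 | sodium 4-{(E)-[5-hydroxy-7-methoxy-4-oxo-3-(2,4,5-trimethoxyphenyl)-4H-chromen-8-yl]diazenyl}benzenesulfonate | COc1cc(O)c2c(=O)c(-c3cc(OC)c(OC)cc3OC)coc2c1/N=N/c1ccc(S(=O)(=O)[O-])cc1.[Na+]
F6 | step 7 | 8-amino-5-hydroxy-7-methoxy-3-(2,4,5-trimethoxyphenyl)-4H-chromen-4-one | COc1cc(O)c2c(=O)c(-c3cc(OC)c(OC)cc3OC)coc2c1N
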